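Percent of the starting material charged was the unit the meeting kept throughout, so that flasks of different charge could be laid side by side. Before it lay two earlier runs and a new flask that keeps their nucleophile charges and changes c(starting material).

| flask | starting material | first nucleophile | second nucleophile | remark | time |
|---|---|---|---|---|---|
| zeta | 10 mM | 16 mM | 22 mM | run made earlier |  |
| delta | 40 mM | 16 mM | 22 mM | run made earlier |  |
| flask | 20 mM | 16.0 mM | 22.0 mM |  | 3.0 d |

| run | time / d | target / % |
|---|---|---|
| zeta | 0.0556 | 19.7 |
| zeta | 0.208 | 45.6 |
| zeta | 0.625 | 30.9 |
| zeta | 2.50 | 0.1 |
| delta | 0.0556 | 19.5 |
| delta | 0.208 | 26.0 |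
| delta | 0.625 | 9.5 |
| delta | 2.50 | 0 |

(readings scatter by 1 percentage point)



- the moment within 3.0 d at which there is most target
- the amount of target, in percent of the starting material charged, at that time

The forecaster argued that target is made and then consumed, and that a simple rate model fell short of the zeta peak, so that, in the words minuted, “I therefore interpolate empirically”; this gave 37 % at 0.22 d.

I, taking the minutes, proposed a smaller task, to start from the zeta run and reckon a correction for the charge at one shared sampling time: at 0.208 d the zeta reading is 45.6 % and the delta reading 26.0 %, each the highest of its run, but the readings stand so far apart that neither need lie at the maximum of its run, and the maximum may move with the charge, so what I reckon is an amount near that time and not the moment of the maximum. Dividing the drop between those readings by the difference in c(starting material) gives 0.00653 mM⁻¹, the fraction of the charge given up as target per extra mM at that time, which I named the charge penalty, in the usual term a sensitivity coefficient, and which carries the scatter of its two readings. The flask, 10.0 mM above the zeta charge, then pays 6.5 percentage points, which put my own figure at 39.1 % near 0.208 d, higher than the forecast's.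

The flask gives 42.3 % at 0.240 d.

    starting material → intermediate (k = 6.69 × 10⁻⁵ s⁻¹)
    first nucleophile + intermediate → target (k = 0.146 L mol⁻¹ s⁻¹)
    second nucleophile + intermediate → other capture product (k = 0.00392 L mol⁻¹ s⁻¹)
    intermediate → solvolysis product (k = 1.57 × 10⁻⁴ s⁻¹)
    starting material + target → side product (k = 3.90 × 10⁻⁴ L mol⁻¹ s⁻¹)
    target → over-reaction product (k = 2.54 × 10⁻⁵ s⁻¹)

The flask stands 3.2 points above the charge-penalty figure and 5.3 points above the forecast, and it lies 3.3 points below the zeta reading where the penalty had reckoned 6.5 points. On the neighbouring flask, with 5.0 mM of starting material and the other charges held, the same penalty adds 3.3 points to the zeta reading and so reckons 48.9 %; that neighbouring flask gives 48.6 %.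

(The numbers in the tables come from a simulation on assumed constants; the scatter is artificial.)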